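The cyclohexene ring is disconnected at its only double bond, C2=C3 (C1 = quaternary carbinol carbon, C4 = benzoyloxy carbon, C7 = exocyclic CH2), by bridging these two carbons with SO2. The precursor is a thiepane 1,1-dioxide whose chain C2–C1(C7)–C6–C5–C4–C3 is 2-C-hydroxymethyl-D-mannitol. C6, C5 and C4 are C3, C4 and C5 of D-mannose, and C1 is set by a formaldehyde aldol at mannose C2. One Ramberg–Bäcklund reaction contracts the seven-membered ring to the carbocycle and creates the cis-alkene between two oxygenated carbons without touching a stereocentre. The benzylidene acetal that shields O4/O5 from base finally becomes the C4 benzoate.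

Key step: step 9

Remark: compounds 1–9 use sugar numbering and 10–17 use the target numbering above. Lactols 2 and 3 (anomers), the benzylidene carbon of 7–14 and the transient centres of 10 and 11 are mixtures that are lost later, so these centres are left undefined in the SMILES.

Step 1
Reactants: 1 2,3:5,6-di-O-isopropylidene-α-D-mannofuranose
Product: 2 2-C-(hydroxymethyl)-2,3:5,6-di-O-isopropylidene-D-mannofuranose
Conditions: 37% aq. HCHO, K2CO3, MeOH, reflux
Reagents that add atoms: formaldehyde C=O
Why: Crossed aldol reaction; the open-chain aldehyde enolises at C2, formaldehyde adds to the dioxolane face anti to the C4 side chain, and only this epimer can re-close to the cis-fused furanose, which sets the quaternary centre with O2 kept cis to O3.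

Step 2
Reactants: 2 2-C-(hydroxymethyl)-2,3:5,6-di-O-isopropylidene-D-mannofuranose
Product: 3 2-C-[(tert-butyldiphenylsilyloxy)methyl]-2,3:5,6-di-O-isopropylidene-D-mannofuranose
Conditions: TBDPSCl (1.05 equiv), imidazole, DMF, 0 °C to rt
Reagents that add atoms: tert-butyl(chloro)diphenylsilane CC(C)(C)[Si](Cl)(c1ccccc1)c1ccccc1
Why: Chemoselective silylation of a primary alcohol in the presence of a lactol OH, as is routine for furanose acetonides; it marks the future C7 arm so that the two CH2O arms on the quaternary carbon stay distinguishable after reduction.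

Step 3
Reactants: 3 2-C-[(tert-butyldiphenylsilyloxy)methyl]-2,3:5,6-di-O-isopropylidene-D-mannofuranose
Product: 4 2-C-[(tert-butyldiphenylsilyloxy)methyl]-2,3:5,6-di-O-isopropylidene-D-mannitol (1,4-diol)
Conditions: NaBH4, EtOH, 0 °C to rt
Reagents that add atoms: none
Why: Borohydride reduction of the lactol through its open aldehyde form; no stereocentre is formed, and the silyl ether and acetonides are inert.

Step 4
Reactants: 4 2-C-[(tert-butyldiphenylsilyloxy)methyl]-2,3:5,6-di-O-isopropylidene-D-mannitol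
Product: 5 2-C-[(tert-butyldiphenylsilyloxy)methyl]-2,3-O-isopropylidene-D-mannitol (1,4,5,6-tetraol)
Conditions: AcOH/H2O 7:3, rt
Reagents that add atoms: none
Why: Selective acetal hydrolysis; the terminal monosubstituted dioxolane cleaves much faster than the crowded internal 2,3-acetonide, and the TBDPS ether tolerates aqueous acetic acid.

Step 5
Reactants: 5 2-C-[(tert-butyldiphenylsilyloxy)methyl]-2,3-O-isopropylidene-D-mannitol
Product: 6 2-C-[(tert-butyldiphenylsilyloxy)methyl]-2,3-O-isopropylidene-1,6-di-O-tosyl-D-mannitol (4,5-diol)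
Conditions: TsCl (2.2 equiv), pyridine, 0 °C
Reagents that add atoms: 4-toluenesulfonyl chloride Cc1ccc(cc1)S(=O)(=O)Cl
Why: Selective sulfonylation of the two primary hydroxyls over the two flanked secondary ones at low temperature, where displacement of the C1 tosylate by the free 4-OH is also slow.

Step 6
Reactants: 6 2-C-[(tert-butyldiphenylsilyloxy)methyl]-2,3-O-isopropylidene-1,6-di-O-tosyl-D-mannitol
Product: 7 4,5-O-benzylidene-2-C-[(tert-butyldiphenylsilyloxy)methyl]-2,3-O-isopropylidene-1,6-di-O-tosyl-D-mannitol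
Conditions: PhCH(OMe)2, CSA (cat.), CH2Cl2, rt
Reagents that add atoms: benzaldehyde dimethyl acetal COC(OC)c1ccccc1
Why: Acid-catalysed transacetalisation on the only remaining diol (erythro, hence a cis-dioxolane); the acetal is base-stable and carries the carbon skeleton of the later C4 benzoate.

Step 7
Reactants: 7 4,5-O-benzylidene-2-C-[(tert-butyldiphenylsilyloxy)methyl]-2,3-O-isopropylidene-1,6-di-O-tosyl-D-mannitol
Product: 8 4,5-O-benzylidene-2-C-[(tert-butyldiphenylsilyloxy)methyl]-1,6-dideoxy-1,6-epithio-2,3-O-isopropylidene-D-mannitol (thiepane)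
Conditions: Na2S·9H2O, DMF, 80 °C, high dilution
Reagents that add atoms: sodium sulfide [Na+].[Na+].[S-2]
Why: Double SN2 thioether formation; sulfide first displaces the unhindered C6 tosylate, then the thiolate closes the ring 7-exo-tet at the neopentyl-type C1, with the chain ends held close by the two cis-dioxolanes and no stereocentre touched.

Step 8
Reactants: 8 thiepane
Product: 9 thiepane 1,1-dioxide of 8
Conditions: mCPBA (2.5 equiv), NaHCO3, CH2Cl2, 0 °C to rt
Reagents that add atoms: 3-chloroperoxybenzoic acid O=C(OO)c1cccc(Cl)c1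
Why: Sulfide to sulfone oxidation; the bicarbonate buffer keeps both acetals intact and no other oxidisable group is present.

Step 9
Reactants: 9 thiepane 1,1-dioxide
Product: 12 4,5-O-benzylidene-1,6-O-isopropylidene-7-O-TBDPS derivative of (1S,4R,5R,6S)-1-(hydroxymethyl)cyclohex-2-ene-1,4,5,6-tetrol, via alpha-bromo sulfone 10 (not isolated), via episulfone 11 (not isolated)
Conditions: KOH/Al2O3, CBr2F2, t-BuOH/CH2Cl2, 0 °C to rt
Reagents that add atoms: none
Why: Ramberg–Bäcklund reaction in its in-situ halogenation variant, a reaction type known for polyoxygenated cyclic sulfones: KOH deprotonates an α-CH2 of 9, CBr2F2 brominates the carbanion to 10, and deprotonation at the other α-carbon triggers 1,3-elimination of bromide. This C–C bond formation is a 3-exo-tet closure that makes the thiirane dioxide ring of 11 and, with the same bond, closes the six-membered carbocycle across the former seven-membered ring; cheletropic loss of SO2 then leaves C2=C3. No lasting stereocentre is formed or broken: the alkene can only be cis inside the six-membered ring, the transient centres of 10 and 11 vanish, and C1, C4, C5 and C6 carry no acidic hydrogen. The site of bromination is irrelevant because either α-carbon leads to the same episulfone. The selectivity needed is halogenation and 1,3-elimination over E1cB loss of the β-oxygens at C1 and C4; it is secured by tying both oxygens into dioxolane acetals (poor, ring-constrained leaving groups), by the absence of esters, and by fast bromine transfer from CBr2F2, which also avoids carbene addition to the new alkene.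

Step 10
Reactants: 12 silyl-protected cyclohexene
Product: 13 4,5-O-benzylidene-1,6-O-isopropylidene derivative of (1S,4R,5R,6S)-1-(hydroxymethyl)cyclohex-2-ene-1,4,5,6-tetrol (free C7 alcohol)
Conditions: TBAF, THF, rt
Reagents that add atoms: none
Why: Fluoride-induced desilylation; both acetals and the alkene are inert.

Step 11
Reactants: 13 C7 alcohol
Product: 14 7-O-benzoyl-4,5-O-benzylidene-1,6-O-isopropylidene derivative of the same tetrol core
Conditions: BzCl, pyridine, DMAP (cat.), CH2Cl2, 0 °C to rt
Reagents that add atoms: benzoyl chloride O=C(Cl)c1ccccc1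
Why: Standard acylation of the only free hydroxyl group.

Step 12
Reactants: 14 7-benzoate
Product: 17 [(1S,4R,5S,6S)-4-(benzoyloxy)-1,5,6-trihydroxycyclohex-2-en-1-yl]methyl benzoate, via benzoxonium tetrafluoroborate 15 (not isolated), via acetonide hydroxy benzoate 16 (not isolated)
Conditions: Ph3C+ BF4−, MeCN, rt; then H2O, rt
Reagents that add atoms: water O
Why: Hydride abstraction from the benzylidene C–H by the trityl cation gives the 2-phenyl-1,3-dioxolan-2-ylium ion 15, water adds to it, and the hemi-orthoester collapses under stereoelectronic control to the axial ester and equatorial alcohol (O4 pseudoaxial and O5 equatorial in the favoured half-chair), giving 16, whose acetonide is then hydrolysed by the HBF4 released in the same flask.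

Compound list
1 | 2,3:5,6-di-O-isopropylidene-α-D-mannofuranose | O[C@H]1O[C@H]([C@H]2COC(C)(C)O2)[C@@H]2OC(C)(C)O[C@H]12 | starting material
2 | 2-C-(hydroxymethyl)-2,3:5,6-di-O-isopropylidene-D-mannofuranose | OC1O[C@H]([C@H]2COC(C)(C)O2)[C@@H]2OC(C)(C)O[C@]12CO | intermediate
3 | 2-C-[(tert-butyldiphenylsilyloxy)methyl]-2,3:5,6-di-O-isopropylidene-D-mannofuranose | OC1O[C@H]([C@H]2COC(C)(C)O2)[C@@H]2OC(C)(C)O[C@]12CO[Si](c1ccccc1)(c1ccccc1)C(C)(C)C | intermediate
4 | 2-C-[(tert-butyldiphenylsilyloxy)methyl]-2,3:5,6-di-O-isopropylidene-D-mannitol | OC[C@@]1(CO[Si](c2ccccc2)(c2ccccc2)C(C)(C)C)OC(C)(C)O[C@H]1[C@H](O)[C@H]1COC(C)(C)O1 | intermediate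
5 | 2-C-[(tert-butyldiphenylsilyloxy)methyl]-2,3-O-isopropylidene-D-mannitol | OC[C@@]1(CO[Si](c2ccccc2)(c2ccccc2)C(C)(C)C)OC(C)(C)O[C@H]1[C@H](O)[C@H](O)CO | intermediate
6 | 2-C-[(tert-butyldiphenylsilyloxy)methyl]-2,3-O-isopropylidene-1,6-di-O-tosyl-D-mannitol | Cc1ccc(cc1)S(=O)(=O)OC[C@@]1(CO[Si](c2ccccc2)(c2ccccc2)C(C)(C)C)OC(C)(C)O[C@H]1[C@H](O)[C@H](O)COS(=O)(=O)c1ccc(C)cc1 | intermediate
7 | 4,5-O-benzylidene-2-C-[(tert-butyldiphenylsilyloxy)methyl]-2,3-O-isopropylidene-1,6-di-O-tosyl-D-mannitol | Cc1ccc(cc1)S(=O)(=O)OC[C@@]1(CO[Si](c2ccccc2)(c2ccccc2)C(C)(C)C)OC(C)(C)O[C@H]1[C@@H]1OC(c2ccccc2)O[C@@H]1COS(=O)(=O)c1ccc(C)cc1 | intermediate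
8 | 4,5-O-benzylidene-2-C-[(tert-butyldiphenylsilyloxy)methyl]-1,6-dideoxy-1,6-epithio-2,3-O-isopropylidene-D-mannitol (thiepane) | CC(C)(C)[Si](c1ccccc1)(c1ccccc1)OC[C@@]12CSC[C@H]3OC(c4ccccc4)O[C@H]3[C@@H]1OC(C)(C)O2 | intermediate
9 | thiepane 1,1-dioxide of 8 | CC(C)(C)[Si](c1ccccc1)(c1ccccc1)OC[C@@]12CS(=O)(=O)C[C@H]3OC(c4ccccc4)O[C@H]3[C@@H]1OC(C)(C)O2 | intermediate
10 | α-bromo sulfone (bromine on C3) | CC(C)(C)[Si](c1ccccc1)(c1ccccc1)OC[C@@]12CS(=O)(=O)C(Br)[C@H]3OC(c4ccccc4)O[C@H]3[C@@H]1OC(C)(C)O2 | intermediate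
11 | episulfone (thiirane 1,1-dioxide fused at C2–C3 of the new six-membered ring) | CC(C)(C)[Si](c1ccccc1)(c1ccccc1)OC[C@@]12C4C([C@H]3OC(c5ccccc5)O[C@H]3[C@@H]1OC(C)(C)O2)S4(=O)=O | intermediate
12 | 4,5-O-benzylidene-1,6-O-isopropylidene-7-O-TBDPS derivative of (1S,4R,5R,6S)-1-(hydroxymethyl)cyclohex-2-ene-1,4,5,6-tetrol | CC(C)(C)[Si](c1ccccc1)(c1ccccc1)OC[C@@]12C=C[C@H]3OC(c4ccccc4)O[C@H]3[C@@H]1OC(C)(C)O2 | intermediate
13 | C7 alcohol (4,5-O-benzylidene, 1,6-O-isopropylidene) | OC[C@@]12C=C[C@H]3OC(c4ccccc4)O[C@H]3[C@@H]1OC(C)(C)O2 | intermediate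
14 | C7 benzoate (4,5-O-benzylidene, 1,6-O-isopropylidene) | O=C(OC[C@@]12C=C[C@H]3OC(c4ccccc4)O[C@H]3[C@@H]1OC(C)(C)O2)c1ccccc1 | intermediate
15 | 4,5-benzoxonium (2-phenyl-1,3-dioxolan-2-ylium) tetrafluoroborate | O=C(OC[C@@]12C=C[C@H]3O[C+](c4ccccc4)O[C@H]3[C@@H]1OC(C)(C)O2)c1ccccc1.F[B-](F)(F)F | intermediate
16 | 4,7-di-O-benzoyl-1,6-O-isopropylidene compound with free 5-OH | O=C(OC[C@@]12C=C[C@@H](OC(=O)c3ccccc3)[C@@H](O)[C@@H]1OC(C)(C)O2)c1ccccc1 | intermediate
17 | [(1S,4R,5S,6S)-4-(benzoyloxy)-1,5,6-trihydroxycyclohex-2-en-1-yl]methyl benzoate | O=C(OC[C@@]1(O)C=C[C@@H](OC(=O)c2ccccc2)[C@@H](O)[C@@H]1O)c1ccccc1 | target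

Total step count: 12. Longest linear sequence: 12 steps, from 1.

Steps most likely to fail

Step 9 (key step). E1cB expulsion of a β-acetal oxygen from the α-sulfonyl carbanion, or multiple bromination, may outrun the 1,3-elimination under the heterogeneous KOH conditions. The fallback separates halogenation from the base step. From thiepane 8, NCS (CH2Cl2, 0 °C) chlorinates one α-carbon at the sulfide level to give the α-chloro sulfide F1. Buffered mCPBA then gives the α-chloro sulfone F2. A short exposure to t-BuOK in THF at −78 to 0 °C brings about the ring contraction, and the sequence rejoins the route at 12.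

Step 7. SN2 at the neopentyl-type C1 is slow, so intermolecular S-alkylation (oligomerisation) or attack of a second sulfide may compete with closure of the seven-membered ring. The fallback introduces sulfur stepwise. From 7, KSAc (1 equiv, DMF, rt) displaces only the unhindered C6 tosylate to give the thioacetate F3. Slow addition of F3 to NaOMe in MeOH/DMF at 70 °C under high dilution frees the thiolate, which can then only cyclise. The sequence rejoins the route at 8.

Step 12. Hydride abstraction may be slow for the acetal epimer whose C–H lies on the concave face. Regiocontrol may also be lost in the collapse of the hemi-orthoester or through acid-promoted O4 to O5 acyl migration. The fallback differentiates O4 from O5 by protecting the trans-diequatorial pair O5/O6 instead.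
- From 14, aqueous TFA removes both acetals to give the tetraol 7-benzoate F4.
- Butane-2,3-dione, CH(OMe)3 and CSA in MeOH protect only the trans-diequatorial C5/C6 diol, giving the butane-2,3-bisacetal F5.
- BzCl/pyridine acylates the secondary allylic C4–OH but not the tertiary C1–OH, giving the dibenzoate F6.
- TFA/H2O releases the diol, and the sequence rejoins the route at 17.

Further compounds
F1 | step 9 | α-chloro sulfide of thiepane 8 | CC(C)(C)[Si](c1ccccc1)(c1ccccc1)OC[C@@]12CSC(Cl)[C@H]3OC(c4ccccc4)O[C@H]3[C@@H]1OC(C)(C)O2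
F2 | step 9 | α-chloro sulfone | CC(C)(C)[Si](c1ccccc1)(c1ccccc1)OC[C@@]12CS(=O)(=O)C(Cl)[C@H]3OC(c4ccccc4)O[C@H]3[C@@H]1OC(C)(C)O2
F3 | step 7 | 6-S-acetyl-6-thio-1-O-tosyl analogue of 7 | Cc1ccc(cc1)S(=O)(=O)OC[C@@]1(CO[Si](c2ccccc2)(c2ccccc2)C(C)(C)C)OC(C)(C)O[C@H]1[C@@H]1OC(c2ccccc2)O[C@@H]1CSC(C)=O
F4 | step 12 | [(1S,4R,5R,6S)-1,4,5,6-tetrahydroxycyclohex-2-en-1-yl]methyl benzoate | O=C(OC[C@@]1(O)C=C[C@@H](O)[C@@H](O)[C@@H]1O)c1ccccc1
F5 | step 12 | 5,6-O-[(2S,3S)-2,3-dimethoxybutane-2,3-diyl] derivative of F4 | O=C(OC[C@@]1(O)C=C[C@@H](O)[C@H]2O[C@](C)(OC)[C@@](C)(OC)O[C@H]12)c1ccccc1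
F6 | step 12 | 4-O-benzoyl derivative of F5 | O=C(OC[C@@]1(O)C=C[C@@H](OC(=O)c3ccccc3)[C@H]2O[C@](C)(OC)[C@@](C)(OC)O[C@H]12)c1ccccc1
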